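## Retrosynthetic overview

1. The target is a tridepside A–B–C. The plan rests on ring B: C1 bears the aryl ester, C2 a free OH chelated to that ester, C3 H, C4 the oxygen acylated by ring A, C5 H and C6 CH3. It is a resorcinol whose two oxygens must be told apart.
2. Last cuts: the four benzyl groups (one hydrogenolysis) and the A–B ester, made by acylating the unchelated C4–OH of ring B with the ring A acid chloride. Ring A comes from orcylaldehyde: the ring carbon that bears the formyl group becomes the methoxy-bearing C5 (Baeyer–Villiger, methylation), and a new formyl group is placed at C1.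
3. Key cut: ring B opens to a vinylketene (C5, C6, C1, with the ketene carbonyl as C2) and a siloxyalkyne (C3, C4). The ketene oxygen ends as C2–OH and the alkyne oxygen as C4–OSi, so the two oxygens differ from the moment the ring forms.
4. The vinylketene arises by photochemical Wolff rearrangement of an E diazoketone that already carries the ring C aryl ester, so the crowded B–C ester is made on an open-chain enoic acid. The diazo group is installed by diazo transfer to a methyl ketone.
5. Ring order: rings C (orsellinic acid) and A (orcylaldehyde) are bought as arenes. Ring B is the only ring built, and it is built on ring C before ring A is attached.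

Key step: step 10

Remark on the chemistry: the siloxyalkyne carries a trimethylsilyl group on its free carbon, because that compound comes in one flask from a silylynolate, whereas O-silylation of the unsubstituted ynolate competes with C-silylation to a silylketene; the extra silyl group ends on C3 of ring B and is removed by acid before isolation. The target has no stereocentre, and the only stereochemical element of the route is the E geometry of the enoate.

## Route

Step 1
Reactants: 1 orsellinic acid (2,4-dihydroxy-6-methylbenzoic acid)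
Product: 2 benzyl 2,4-dihydroxy-6-methylbenzoate
Conditions: BnBr (1.05 equiv), KHCO3, DMF, rt
Reagents that add atoms: benzyl bromide, BrCc1ccccc1
Why: Carboxylate alkylation (SN2 esterification): KHCO3 deprotonates only the carboxylic acid, so benzyl bromide should esterify it without touching the phenols, and room temperature avoids the easy decarboxylation of 1.

Step 2
Reactants: 2 benzyl 2,4-dihydroxy-6-methylbenzoate
Product: 3 benzyl 2-hydroxy-4-(methoxymethoxy)-6-methylbenzoate
Conditions: MOMCl (1.1 equiv), i-Pr2NEt, CH2Cl2, 0 °C → rt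
Reagents that add atoms: chloromethyl methyl ether, COCCl
Why: Selective O-alkylation (Williamson type): the C2 hydroxyl is held in a hydrogen bond to the ester carbonyl, so the free and more acidic C4 hydroxyl should take up the methoxymethyl group with one equivalent of reagent.

Step 3
Reactants: 3 benzyl 2-hydroxy-4-(methoxymethoxy)-6-methylbenzoate
Product: 4 benzyl 2-(benzyloxy)-4-(methoxymethoxy)-6-methylbenzoate
Conditions: BnBr, K2CO3, DMF, 60 °C
Reagents that add atoms: benzyl bromide, BrCc1ccccc1
Why: Williamson ether synthesis: with C4 blocked, carbonate in warm DMF breaks the chelate and the C2 phenoxide is benzylated, while the acetal and the di-ortho-substituted benzyl ester are inert to this base.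

Step 4
Reactants: 4 benzyl 2-(benzyloxy)-4-(methoxymethoxy)-6-methylbenzoate
Product: 5 benzyl 2-(benzyloxy)-4-hydroxy-6-methylbenzoate (ring C phenol)
Conditions: HCl (cat.), MeOH/THF, 50 °C
Reagents that add atoms: none
Why: Acid-catalysed acetal exchange: the MOM acetal is passed on to methanol under conditions that leave the aryl benzyl ether and the hindered benzyl ester alone, which frees only the C4 phenol.

Step 5
Reactants: 6 butane-2,3-dione; 7 tert-butyl (triphenylphosphoranylidene)acetate
Product: 8 tert-butyl (E)-3-methyl-4-oxopent-2-enoate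
Conditions: 6 (3 equiv), CH2Cl2, 0 °C → rt
Reagents that add atoms: none
Why: Wittig olefination with a stabilised ylide: the α-dicarbonyl ketone is electrophilic enough to react at room temperature, the excess of 6 suppresses a second olefination, and the stabilised ylide should place the ester trans to the larger acetyl group (E), any Z isomer being removed by chromatography.

Step 6
Reactants: 8 tert-butyl (E)-3-methyl-4-oxopent-2-enoate
Product: 9 (E)-3-methyl-4-oxopent-2-enoic acid
Conditions: CF3CO2H/CH2Cl2 (1:3), rt
Reagents that add atoms: none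
Why: Acidolysis of a tert-butyl ester (loss of isobutene), which needs neither nucleophile nor base and so should leave the electrophilic E enone untouched.

Step 7
Reactants: 5 ring C phenol; 9 (E)-3-methyl-4-oxopent-2-enoic acid
Product: 10 benzyl 2-(benzyloxy)-6-methyl-4-{[(E)-3-methyl-4-oxopent-2-enoyl]oxy}benzoate
Conditions: DCC, DMAP (cat.), CH2Cl2, 0 °C → rt
Reagents that add atoms: none
Why: Steglich esterification: the carboxyl group of 9 sits on an unhindered =CH carbon, so the only free hydroxyl of 5 should be acylated readily, and this ordinary ester later becomes the crowded B–C depside link.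

Step 8
Reactants: 10 methyl ketone aryl ester
Product: 13 benzyl 2-(benzyloxy)-4-{[(E)-5-diazo-3-methyl-4-oxopent-2-enoyl]oxy}-6-methylbenzoate, via lithium enolate 11 (not isolated), via trifluoroacetyl ketone 12 (not isolated)
Conditions: LiN(SiMe3)2 (1.1 equiv), THF, −78 °C (10 added to the base); CF3CO2CH2CF3, −78 °C; aq HCl quench; then MsN3, Et3N, H2O (1 equiv), MeCN, rt; product kept cold and dilute and used at once
Reagents that add atoms: methanesulfonyl azide, CS(=O)(=O)N=[N+]=[N-]; 2,2,2-trifluoroethyl trifluoroacetate, O=C(OCC(F)(F)F)C(F)(F)F (CF3CO group of 12 only); LiN(SiMe3)2, [Li]N([Si](C)(C)C)[Si](C)(C)C (lithium of 11 only)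
Why: Detrifluoroacetylative diazo transfer (Regitz type): kinetic enolisation at the only enolisable ketone position gives 11, trifluoroacetylation activates it as 1,3-diketone 12, and the sulfonyl azide with Et3N transfers N2 with loss of the trifluoroacetyl group; this path is taken instead of acylating diazomethane with an acid chloride because diazomethane would add as a 1,3-dipole to the doubly activated C=C bond.

Step 9
Reactants: 14 (trimethylsilyl)diazomethane
Product: 17 1-(triisopropylsilyloxy)-2-(trimethylsilyl)ethyne, via lithiated diazo compound 15 (not isolated), via lithium silylynolate 16 (not isolated)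
Conditions: n-BuLi, THF, −78 °C; CO (1 atm), −78 °C; i-Pr3SiOTf, −78 → 0 °C
Reagents that add atoms: carbon monoxide, [C-]#[O+]; triisopropylsilyl trifluoromethanesulfonate, CC(C)[Si](OS(=O)(=O)C(F)(F)F)(C(C)C)C(C)C; n-butyllithium, [Li]CCCC (lithium of 15 and 16 only)
Why: Carbonylation of a lithiated silyldiazomethane followed by O-silylation of the ynolate: 15 takes up CO and loses N2 to give 16, and the bulky, oxophilic triisopropylsilyl triflate should silylate it on oxygen rather than on carbon, as hindered silylating agents do with ynolates.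

Step 10
Reactants: 13 diazoketone; 17 1-(triisopropylsilyloxy)-2-(trimethylsilyl)ethyne
Product: 22 benzyl 2-(benzyloxy)-4-{[2-hydroxy-6-methyl-4-(triisopropylsilyloxy)benzoyl]oxy}-6-methylbenzoate (B–C didepside), via vinylketene 18 (not isolated), via vinylcyclobutenone 19 (not isolated), via dienylketene 20 (not isolated), via C3-silylated phenol 21 (not isolated)
Conditions: 17 (2 equiv), degassed ClCH2CH2Cl (0.1 M), hν (365 nm LED), 20 °C; then 80 °C; concentrate; CF3CO2H, CH2Cl2, 0 °C
Reagents that add atoms: none
Why: Light expels N2 from 13 and the alkenyl group shifts to the former diazo carbon (photochemical Wolff rearrangement, which also makes C5–C6) to give vinylketene 18, whose carbonyl carbon is attacked by the silicon-bearing carbon of 17 in a (2+2) cycloaddition that gives cyclobutenone 19 and with it the C2–C3 and C4–C5 bonds. On warming, 19 opens reversibly in a four-electron electrocyclic step to dienylketene 20, of which only the isomer with ketene and alkenyl group cis can close; this six-electron electrocyclisation forms C1–C2 and so the six-membered ring B, and enolisation of the dienone gives phenol 21. The closest known chemistry is the Danheiser benzannulation in its diazoketone version with trialkylsilyloxyalkynes, which delivers resorcinol monosilyl ethers. Regiochemistry needs the alkyne carbon remote from oxygen to bond to the ketene carbonyl: the oxygen lone pair makes that carbon the nucleophilic one and the silyl group on it stabilises the positive charge developing at the oxygen-bearing carbon, so both effects agree and C2 ends as free OH and C4 as OSi(i-Pr)3. The E alkene of 13 holds the aryl ester away from the ketene, which keeps the ester carbonyl from capturing it as a pyranone and puts H rather than the ester on the inside of the closing triene, and 365 nm light is chosen so that the aryl ester and enoate chromophores absorb little. No stereocentre survives (C4 of 19 is racemic and is lost on ring opening), and CF3CO2H finally protonates C3, ortho to both oxygens, ipso to silicon, so the placeholder leaves while the aryl O–Si bond, the benzyl groups and the esters stay.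

Step 11
Reactants: 22 silylated B–C didepside
Product: 23 benzyl 2-(benzyloxy)-4-[(2,4-dihydroxy-6-methylbenzoyl)oxy]-6-methylbenzoate
Conditions: Bu4NF (1.1 equiv), AcOH (1.5 equiv), THF, 0 °C
Reagents that add atoms: none
Why: Fluoride-induced cleavage of an aryl silyl ether: formation of the Si–F bond drives the reaction at 0 °C, and the acetic acid buffer keeps the phenoxide protonated so that the aryl ester links are not exchanged.

Step 12
Reactants: 24 orcylaldehyde (2,4-dihydroxy-6-methylbenzaldehyde)
Product: 25 2,4-bis(benzyloxy)-6-methylbenzaldehyde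
Conditions: BnBr (2.4 equiv), K2CO3, DMF, 60 °C
Reagents that add atoms: benzyl bromide, BrCc1ccccc1
Why: Double Williamson ether synthesis, in which warm DMF is needed for the hydroxyl chelated to the aldehyde and the aldehyde offers no α-hydrogen to the base.

Step 13
Reactants: 25 2,4-bis(benzyloxy)-6-methylbenzaldehyde
Product: 27 2,4-bis(benzyloxy)-6-methylphenol, via aryl formate 26 (not isolated)
Conditions: mCPBA, CH2Cl2, 0 °C → rt; then K2CO3, MeOH, rt
Reagents that add atoms: 3-chloroperbenzoic acid, O=C(OO)c1cccc(Cl)c1
Why: Baeyer–Villiger oxidation of an electron-rich benzaldehyde (Dakin-type outcome): the aryl group, activated by ortho and para alkoxy groups, migrates in preference to hydride to give formate 26, which mild methanolysis turns into the phenol, so the ring carbon that bore the formyl group gains the future C5 oxygen.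

Step 14
Reactants: 27 2,4-bis(benzyloxy)-6-methylphenol
Product: 28 1,5-bis(benzyloxy)-2-methoxy-3-methylbenzene
Conditions: MeI, K2CO3, acetone, reflux
Reagents that add atoms: iodomethane, CI
Why: Williamson methylation of the only free phenol, carried out at once because the electron-rich phenol 27 is sensitive to air.

Step 15
Reactants: 28 1,5-bis(benzyloxy)-2-methoxy-3-methylbenzene
Product: 30 2,4-bis(benzyloxy)-5-methoxy-6-methylbenzaldehyde, via iminium chloride 29 (not isolated)
Conditions: POCl3, DMF, 0 → 60 °C; then aq NaOAc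
Reagents that add atoms: N,N-dimethylformamide, CN(C)C=O; water, O; POCl3, O=P(Cl)(Cl)Cl (chloride of 29 only)
Why: Vilsmeier–Haack formylation: of the two free ring positions, the one between methyl and benzyloxy (para to the other benzyloxy group) is less crowded than the one between the two benzyloxy groups, as in the formylation of orcinol diethers, so iminium salt 29 and after hydrolysis the aldehyde should form at the future C1.

Step 16
Reactants: 30 2,4-bis(benzyloxy)-5-methoxy-6-methylbenzaldehyde
Product: 31 2,4-bis(benzyloxy)-5-methoxy-6-methylbenzoic acid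
Conditions: NaClO2, NaH2PO4, 2-methyl-2-butene, t-BuOH/THF/H2O, rt
Reagents that add atoms: sodium chlorite, [Na+].[O-]Cl=O
Why: Pinnick oxidation: chlorous acid oxidises the aldehyde without touching the benzyl ethers, and 2-methyl-2-butene traps the hypochlorous acid that would otherwise chlorinate the activated C3 position.

Step 17
Reactants: 31 ring A acid; 23 B–C didepside diol
Product: 33 benzyl 2-(benzyloxy)-4-{[4-{[2,4-bis(benzyloxy)-5-methoxy-6-methylbenzoyl]oxy}-2-hydroxy-6-methylbenzoyl]oxy}-6-methylbenzoate, via acid chloride 32 (not isolated)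
Conditions: 31, (COCl)2, DMF (cat.), CH2Cl2, 0 °C → rt, concentrate; then 23 (1.0 equiv), Et3N, DMAP (cat.), CH2Cl2, 0 °C
Reagents that add atoms: oxalyl chloride, O=C(Cl)C(=O)Cl (chlorine of 32 only)
Why: Acid chloride formation and DMAP-catalysed acylation of a phenol: the C2 hydroxyl of ring B is chelated to and flanked by the B–C ester, so one equivalent of the hindered acid chloride 32 should acylate only the free C4 hydroxyl, the selectivity on which classical depside couplings rely.

Step 18
Reactants: 33 tetrabenzyl tridepside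
Product: 34 4-{[4-{[2,4-dihydroxy-5-methoxy-6-methylbenzoyl]oxy}-2-hydroxy-6-methylbenzoyl]oxy}-2-hydroxy-6-methylbenzoic acid (target CNP0327242.0)
Conditions: H2 (1 atm), 10% Pd/C, EtOAc/THF, rt
Reagents that add atoms: none
Why: Catalytic hydrogenolysis: the three aryl benzyl ethers and the benzyl ester are cleaved under neutral conditions at room temperature, which spares both depside esters, the methyl ether and the decarboxylation-prone free acid.

## Compound list

1 | orsellinic acid | Cc1cc(O)cc(O)c1C(=O)O | starting material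
2 | benzyl 2,4-dihydroxy-6-methylbenzoate | Cc1cc(O)cc(O)c1C(=O)OCc1ccccc1 | intermediate
3 | benzyl 2-hydroxy-4-(methoxymethoxy)-6-methylbenzoate | Cc1cc(OCOC)cc(O)c1C(=O)OCc1ccccc1 | intermediate
4 | benzyl 2-(benzyloxy)-4-(methoxymethoxy)-6-methylbenzoate | Cc1cc(OCOC)cc(OCc2ccccc2)c1C(=O)OCc1ccccc1 | intermediate
5 | benzyl 2-(benzyloxy)-4-hydroxy-6-methylbenzoate | Cc1cc(O)cc(OCc2ccccc2)c1C(=O)OCc1ccccc1 | intermediate
6 | butane-2,3-dione | CC(=O)C(C)=O | starting material
7 | tert-butyl (triphenylphosphoranylidene)acetate | CC(C)(C)OC(=O)C=P(c1ccccc1)(c1ccccc1)c1ccccc1 | starting material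
8 | tert-butyl (E)-3-methyl-4-oxopent-2-enoate | CC(=O)/C(C)=C/C(=O)OC(C)(C)C | intermediate
9 | (E)-3-methyl-4-oxopent-2-enoic acid | CC(=O)/C(C)=C/C(=O)O | intermediate
10 | benzyl 2-(benzyloxy)-6-methyl-4-{[(E)-3-methyl-4-oxopent-2-enoyl]oxy}benzoate | CC(=O)/C(C)=C/C(=O)Oc1cc(C)c(C(=O)OCc2ccccc2)c(OCc2ccccc2)c1 | intermediate
11 | lithium enolate of 10 (enolised at the acetyl CH3) | [Li+].[O-]C(=C)/C(C)=C/C(=O)Oc1cc(C)c(C(=O)OCc2ccccc2)c(OCc2ccccc2)c1 | intermediate
12 | benzyl 2-(benzyloxy)-6-methyl-4-{[(E)-7,7,7-trifluoro-3-methyl-4,6-dioxohept-2-enoyl]oxy}benzoate | O=C(CC(=O)/C(C)=C/C(=O)Oc1cc(C)c(C(=O)OCc2ccccc2)c(OCc2ccccc2)c1)C(F)(F)F | intermediate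
13 | benzyl 2-(benzyloxy)-4-{[(E)-5-diazo-3-methyl-4-oxopent-2-enoyl]oxy}-6-methylbenzoate | [N-]=[N+]=CC(=O)/C(C)=C/C(=O)Oc1cc(C)c(C(=O)OCc2ccccc2)c(OCc2ccccc2)c1 | intermediate
14 | (trimethylsilyl)diazomethane | C[Si](C)(C)C=[N+]=[N-] | starting material
15 | lithio(trimethylsilyl)diazomethane | [Li]C(=[N+]=[N-])[Si](C)(C)C | intermediate
16 | lithium (trimethylsilyl)ethynolate | [Li+].[O-]C#C[Si](C)(C)C | intermediate
17 | 1-(triisopropylsilyloxy)-2-(trimethylsilyl)ethyne | C[Si](C)(C)C#CO[Si](C(C)C)(C(C)C)C(C)C | intermediate
18 | vinylketene, aryl (E)-3-methyl-5-oxopenta-2,4-dienoate | O=C=C/C(C)=C/C(=O)Oc1cc(C)c(C(=O)OCc2ccccc2)c(OCc2ccccc2)c1 | intermediate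
19 | 4-alkenyl-3-(triisopropylsilyloxy)-2-(trimethylsilyl)cyclobut-2-enone (racemic at C4, E alkene) | O=C1C([Si](C)(C)C)=C(O[Si](C(C)C)(C(C)C)C(C)C)C1/C(C)=C/C(=O)Oc1cc(C)c(C(=O)OCc2ccccc2)c(OCc2ccccc2)c1 | intermediate
20 | dienylketene (ketenyl and alkenyl groups cis on the siloxy alkene, enoate E) | O=C=C([Si](C)(C)C)/C(O[Si](C(C)C)(C(C)C)C(C)C)=C\C(C)=C\C(=O)Oc1cc(C)c(C(=O)OCc2ccccc2)c(OCc2ccccc2)c1 | intermediate
21 | B–C didepside with SiMe3 on C3 of ring B | Cc1cc(O[Si](C(C)C)(C(C)C)C(C)C)c([Si](C)(C)C)c(O)c1C(=O)Oc1cc(C)c(C(=O)OCc2ccccc2)c(OCc2ccccc2)c1 | intermediate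
22 | benzyl 2-(benzyloxy)-4-{[2-hydroxy-6-methyl-4-(triisopropylsilyloxy)benzoyl]oxy}-6-methylbenzoate | Cc1cc(O[Si](C(C)C)(C(C)C)C(C)C)cc(O)c1C(=O)Oc1cc(C)c(C(=O)OCc2ccccc2)c(OCc2ccccc2)c1 | intermediate
23 | benzyl 2-(benzyloxy)-4-[(2,4-dihydroxy-6-methylbenzoyl)oxy]-6-methylbenzoate | Cc1cc(O)cc(O)c1C(=O)Oc1cc(C)c(C(=O)OCc2ccccc2)c(OCc2ccccc2)c1 | intermediate
24 | orcylaldehyde (2,4-dihydroxy-6-methylbenzaldehyde) | Cc1cc(O)cc(O)c1C=O | starting material
25 | 2,4-bis(benzyloxy)-6-methylbenzaldehyde | Cc1cc(OCc2ccccc2)cc(OCc2ccccc2)c1C=O | intermediate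
26 | 2,4-bis(benzyloxy)-6-methylphenyl formate | Cc1cc(OCc2ccccc2)cc(OCc2ccccc2)c1OC=O | intermediate
27 | 2,4-bis(benzyloxy)-6-methylphenol | Cc1cc(OCc2ccccc2)cc(OCc2ccccc2)c1O | intermediate
28 | 1,5-bis(benzyloxy)-2-methoxy-3-methylbenzene | COc1c(C)cc(OCc2ccccc2)cc1OCc1ccccc1 | intermediate
29 | [2,4-bis(benzyloxy)-5-methoxy-6-methylbenzylidene]dimethyliminium chloride | COc1c(C)c(C=[N+](C)C)c(OCc2ccccc2)cc1OCc1ccccc1.[Cl-] | intermediate
30 | 2,4-bis(benzyloxy)-5-methoxy-6-methylbenzaldehyde | COc1c(C)c(C=O)c(OCc2ccccc2)cc1OCc1ccccc1 | intermediate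
31 | 2,4-bis(benzyloxy)-5-methoxy-6-methylbenzoic acid | COc1c(C)c(C(=O)O)c(OCc2ccccc2)cc1OCc1ccccc1 | intermediate
32 | 2,4-bis(benzyloxy)-5-methoxy-6-methylbenzoyl chloride | COc1c(C)c(C(=O)Cl)c(OCc2ccccc2)cc1OCc1ccccc1 | intermediate
33 | tetrabenzyl tridepside | COc1c(OCc2ccccc2)cc(OCc2ccccc2)c(C(=O)Oc2cc(C)c(C(=O)Oc3cc(C)c(C(=O)OCc4ccccc4)c(OCc4ccccc4)c3)c(O)c2)c1C | intermediate
34 | CNP0327242.0 | COc1c(O)cc(O)c(C(=O)Oc2cc(C)c(C(=O)Oc3cc(C)c(C(=O)O)c(O)c3)c(O)c2)c1C | target

## Step count and risks

Total step count: 18.
Longest linear sequence: 10 steps (1, 2, 3, 4, 7, 8, 10, 11, 17, 18).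

**Steps most likely to fail**

**1. Step 10 (key step).**
- The (2+2) addition to the hindered, doubly silylated alkyne may be slower than self-condensation of the ketene or its capture by phenol already formed.
- The light may isomerise the E enoate, after which the ester carbonyl can trap the ketene.
- The aryl ester may suffer photo-Fries cleavage.

Fallback: a classical depside esterification that takes ring B from the aromatic pool. It sets out from 2 (with 5 as partner) and comes back at 22. Selective silylation of the unchelated hydroxyl of 2 (i-Pr3SiCl, imidazole, DMF) should give benzyl 2-hydroxy-6-methyl-4-(triisopropylsilyloxy)benzoate F1. Hydrogenolysis of its benzyl ester (H2, Pd/C, EtOAc) should give 2-hydroxy-6-methyl-4-(triisopropylsilyloxy)benzoic acid F2. F2 is then condensed with phenol 5 (DCC, toluene, rt) to give 22.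

**2. Step 8.**
- The enolate may add in conjugate fashion to acceptor that is not yet enolised.
- The base may attack the activated aryl ester.
- The diazoketone may add as a dipole to the activated alkene of a second molecule during concentration.

Fallback: a route without strong base that builds the diazo group by substitution and elimination. It sets out from 10 and comes back at 13. Soft enolisation (Me3SiOTf, Et3N, CH2Cl2, 0 °C) should give benzyl 2-(benzyloxy)-6-methyl-4-{[(E)-3-methyl-4-(trimethylsilyloxy)penta-2,4-dienoyl]oxy}benzoate F3. NBS (THF, −78 °C) should convert it into benzyl 2-(benzyloxy)-4-{[(E)-5-bromo-3-methyl-4-oxopent-2-enoyl]oxy}-6-methylbenzoate F4. N,N'-ditosylhydrazine with DBU (THF, 0 °C, short contact) should then displace bromide and lose two sulfinate units to give 13.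

**3. Step 17.**
- Acyl transfer from the di-ortho-substituted acid chloride may be sluggish.
- The chelated C2 hydroxyl may be acylated as well.
- The base may promote ester exchange within the didepside.

Fallback: a change of protecting-group plan so that only one hydroxyl is ever free. It sets out from 22 (with 31 as partner) and comes back at 34. Mitsunobu benzylation (BnOH, PPh3, DIAD, THF) should give benzyl 2-(benzyloxy)-4-{[2-(benzyloxy)-6-methyl-4-(triisopropylsilyloxy)benzoyl]oxy}-6-methylbenzoate F5. Buffered desilylation (Bu4NF, AcOH, THF, 0 °C) should give benzyl 2-(benzyloxy)-4-{[2-(benzyloxy)-4-hydroxy-6-methylbenzoyl]oxy}-6-methylbenzoate F6. Condensation with acid 31 through its mixed trifluoroacetic anhydride ((CF3CO)2O, toluene, rt) should give the pentabenzyl tridepside F7. Hydrogenolysis (H2, Pd/C, EtOAc/THF) then gives 34.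

## Further compounds

F1 | step 10 | benzyl 2-hydroxy-6-methyl-4-(triisopropylsilyloxy)benzoate | Cc1cc(O[Si](C(C)C)(C(C)C)C(C)C)cc(O)c1C(=O)OCc1ccccc1
F2 | step 10 | 2-hydroxy-6-methyl-4-(triisopropylsilyloxy)benzoic acid | Cc1cc(O[Si](C(C)C)(C(C)C)C(C)C)cc(O)c1C(=O)O
F3 | step 8 | benzyl 2-(benzyloxy)-6-methyl-4-{[(E)-3-methyl-4-(trimethylsilyloxy)penta-2,4-dienoyl]oxy}benzoate | C=C(O[Si](C)(C)C)/C(C)=C/C(=O)Oc1cc(C)c(C(=O)OCc2ccccc2)c(OCc2ccccc2)c1
F4 | step 8 | benzyl 2-(benzyloxy)-4-{[(E)-5-bromo-3-methyl-4-oxopent-2-enoyl]oxy}-6-methylbenzoate | BrCC(=O)/C(C)=C/C(=O)Oc1cc(C)c(C(=O)OCc2ccccc2)c(OCc2ccccc2)c1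
F5 | step 17 | benzyl 2-(benzyloxy)-4-{[2-(benzyloxy)-6-methyl-4-(triisopropylsilyloxy)benzoyl]oxy}-6-methylbenzoate | Cc1cc(O[Si](C(C)C)(C(C)C)C(C)C)cc(OCc2ccccc2)c1C(=O)Oc1cc(C)c(C(=O)OCc2ccccc2)c(OCc2ccccc2)c1
F6 | step 17 | benzyl 2-(benzyloxy)-4-{[2-(benzyloxy)-4-hydroxy-6-methylbenzoyl]oxy}-6-methylbenzoate | Cc1cc(O)cc(OCc2ccccc2)c1C(=O)Oc1cc(C)c(C(=O)OCc2ccccc2)c(OCc2ccccc2)c1
F7 | step 17 | pentabenzyl tridepside | COc1c(OCc2ccccc2)cc(OCc2ccccc2)c(C(=O)Oc2cc(C)c(C(=O)Oc3cc(C)c(C(=O)OCc4ccccc4)c(OCc4ccccc4)c3)c(OCc3ccccc3)c2)c1C
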